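**Plan** (ring numbering: C1 carbinol carbon, C2 its CH2 neighbour, C3=C4 the alkene with methyl on C4, C5 the carbon bearing CH2OAr, C6 the gem-dimethyl carbon)
1. Cuts: the aryl ether O–CH2 and the ester O–acyl bond last; then the ring alkene C3=C4 (metathesis); then C2–C3 and C1–C6 together, which frees the two-carbon unit C1–C2 as a vinyl group.
2. Enabling feature: in the cyclohexene ring the carbinol C1 lies between the quaternary C6 and the CH2 C2 that is bonded to the sp2 carbon C3. This C(sp2)–CH2–CH(O)–C(tertiary) array is the retron of a conjunctive cross-coupling of a vinylboron ate complex, with boron as the masked C1 oxygen.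
3. Forward: prenol → epoxide → isopropenyl opening (C5 with its C4 unit) → tertiary boronic ester at C6 → three-component coupling with ethenyllithium and ethenyl triflate (C1–C6 and C2–C3 in one operation) → oxidation → ring-closing metathesis (C3=C4, the only carbocycle) → acylation → desilylation → aryl ether.
4. Stereochemistry: C5 comes from the Sharpless epoxide (inversion on opening); C1 comes from the chiral palladium catalyst and is carried through stereoretentive C–B oxidation. The two centres are set independently, which gives the cis relation of the C1 oxygen and the C5 CH2O arm. The acyl stereocentre is bought with (R)-2-methylbutanoic acid.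

Key step: step 6

Remark (a): ethenyllithium is used as a halide-free stock solution (standard preparation from tetravinylstannane and n-butyllithium) and is counted, like ethenyl trifluoromethanesulfonate and (R)-2-methylbutanoic acid, as a purchasable reagent.
Remark (b): MandyPhos is 1,1′-bis[bis(4-methoxy-3,5-dimethylphenyl)phosphino]-2,2′-bis[(R)-α-(dimethylamino)benzyl]ferrocene; its (Sp,Sp) form is assumed to give the (4R) C–B centre, and its mirror image is used instead if the sense of induction is the opposite.

**Step 1**
Reactants: 1 3-methylbut-2-en-1-ol (prenol)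
Product: 2 [(2S)-3,3-dimethyloxiran-2-yl]methanol
Conditions: Ti(OiPr)4 (5 mol %), L-(+)-diethyl tartrate (6 mol %), t-BuOOH, 4 Å molecular sieves, CH2Cl2, −20 °C
Reagents that add atoms: tert-butyl hydroperoxide, CC(C)(C)OO
Why: Katsuki–Sharpless asymmetric epoxidation of a primary allylic alcohol, in which the titanium–L-tartrate complex delivers oxygen to one enantiotopic face and sets the (S) epoxide carbon that becomes C5.

**Step 2**
Reactants: 2 [(2S)-3,3-dimethyloxiran-2-yl]methanol
Product: 3 tert-butyl{[(2S)-3,3-dimethyloxiran-2-yl]methoxy}dimethylsilane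
Conditions: TBSCl, imidazole, CH2Cl2, 0 °C to rt
Reagents that add atoms: tert-butyldimethylsilyl chloride, CC(C)(C)[Si](C)(C)Cl
Why: Routine silylation of the primary alcohol, which blocks Payne rearrangement in the next step and masks the future aryl ether oxygen without touching the stereocentre.

**Step 3**
Reactants: 3 tert-butyl{[(2S)-3,3-dimethyloxiran-2-yl]methoxy}dimethylsilane; 4 prop-1-en-2-ylmagnesium bromide (isopropenylmagnesium bromide)
Product: 5 (3R)-3-{[tert-butyl(dimethyl)silyl]oxymethyl}-2,4-dimethylpent-4-en-2-ol
Conditions: 4 (2 equiv), CuBr·SMe2 (10 mol %), THF, −30 to 0 °C; aq NH4Cl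
Reagents that add atoms: none
Why: Copper-catalysed Grignard opening of an epoxide (SN2), in which the alkenyl group should attack the secondary carbon because the other epoxide carbon is tertiary, with inversion, so that the future C5 is fixed and the tertiary alcohol marks the future C6.

**Step 4**
Reactants: 5 (3R)-3-{[tert-butyl(dimethyl)silyl]oxymethyl}-2,4-dimethylpent-4-en-2-ol
Product: 6 methyl (3R)-3-{[tert-butyl(dimethyl)silyl]oxymethyl}-2,4-dimethylpent-4-en-2-yl oxalate
Conditions: ClC(O)CO2Me, Et3N, DMAP (cat.), CH2Cl2, 0 °C
Reagents that add atoms: methyl chlorooxoacetate, COC(=O)C(=O)Cl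
Why: Acylation of the tertiary alcohol with an oxalyl chloride half ester should give the radical precursor for deoxygenative functionalisation, and no stereocentre is affected.

**Step 5**
Reactants: 6 methyl (3R)-3-{[tert-butyl(dimethyl)silyl]oxymethyl}-2,4-dimethylpent-4-en-2-yl oxalate
Product: 8 tert-butyldimethyl{[(2R)-3-methyl-2-(prop-1-en-2-yl)-3-(4,4,5,5-tetramethyl-1,3,2-dioxaborolan-2-yl)butyl]oxy}silane, via catechol boronate 7 (not isolated)
Conditions: B2cat2, Ir(ppy)3 (1 mol %), DMF, blue LEDs, rt; then pinacol, Et3N
Reagents that add atoms: bis(catecholato)diboron, B1(Oc2ccccc2O1)B1Oc2ccccc2O1; pinacol, CC(C)(O)C(C)(C)O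
Why: Photoredox deoxygenative radical borylation of a tertiary alkyl methyl oxalate, in which single-electron reduction and C–O fragmentation give the tertiary radical at the non-stereogenic carbon, the diboron reagent borylates it and pinacol exchange gives the stable ester, the neighbouring stereocentre being untouched.

**Step 6**
Reactants: 8 tert-butyldimethyl{[(2R)-3-methyl-2-(prop-1-en-2-yl)-3-(4,4,5,5-tetramethyl-1,3,2-dioxaborolan-2-yl)butyl]oxy}silane; 9 ethenyllithium (vinyllithium); 10 ethenyl trifluoromethanesulfonate (vinyl triflate)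
Product: 13 (4R,6S)-6-{[tert-butyl(dimethyl)silyl]oxymethyl}-5,5,7-trimethylocta-1,7-dien-4-ol, via lithium vinylboron ate complex 11 (not isolated), via homoallylic pinacol boronate 12 (not isolated)
Conditions: 9, Et2O–THF, −78 to 0 °C; then Pd(OAc)2 (2 mol %), (Sp,Sp)-MandyPhos (2.4 mol %), 10, THF, 60 °C; then NaOH, H2O2, 0 °C to rt
Reagents that add atoms: hydrogen peroxide, OO
Why: Proposed new method: ethenyllithium adds to the tertiary boronic ester to give a four-coordinate vinylboron ate complex, the cationic vinylpalladium species formed by oxidative addition of 10 to zerovalent palladium binds the B-vinyl group and triggers a 1,2-metalate shift in which the tertiary carbon migrates from boron to the alpha carbon anti to palladium, and reductive elimination then joins the beta CH2 to the vinyl carbon, so that C1–C6 and C2–C3 arise in one catalytic turnover before stereoretentive oxidation of the C–B bond. The closest known reaction type is the palladium-catalysed conjunctive cross-coupling of vinylboron ate complexes with alkenyl triflates, established for aryl and for less hindered alkyl migrating groups; the extension to a tertiary, beta-branched migrating group is supported by the ready 1,2-migration of tertiary alkyl groups in Zweifel olefination and in radical-induced rearrangements of vinylboron ate complexes. No ring is closed in this step, the cyclohexene ring being closed in step 7. The new carbinol stereocentre is set by the chiral bisphosphine on palladium, which selects the enantiotopic face of the B-vinyl group, while the existing stereocentre lies beyond the quaternary carbon and should exert little bias. The step needs the conjunctive pathway to outrun direct Suzuki-type transfer of the vinyl group and beta-hydride loss, which the wide-bite-angle ligand and the halide-free triflate electrophile should secure, and it needs the isopropenyl group of 8 to stay untouched, which is expected because that alkene carries no boron ate activator.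

**Step 7**
Reactants: 13 (4R,6S)-6-{[tert-butyl(dimethyl)silyl]oxymethyl}-5,5,7-trimethylocta-1,7-dien-4-ol
Product: 14 (1R,5S)-5-{[tert-butyl(dimethyl)silyl]oxymethyl}-4,6,6-trimethylcyclohex-3-en-1-ol
Conditions: second-generation Grubbs catalyst RuCl2(=CHPh)(H2IMes)(PCy3) (5 mol %), CH2Cl2 (0.005 M), 40 °C
Reagents that add atoms: none
Why: Ring-closing olefin metathesis of the 1,7-diene, helped by the gem-dimethyl group, should close the six-membered ring and form the trisubstituted C3=C4 alkene with loss of ethene, no stereocentre being involved.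

**Step 8**
Reactants: 14 (1R,5S)-5-{[tert-butyl(dimethyl)silyl]oxymethyl}-4,6,6-trimethylcyclohex-3-en-1-ol; 15 (2R)-2-methylbutanoic acid
Product: 16 (1R,5S)-5-{[tert-butyl(dimethyl)silyl]oxymethyl}-4,6,6-trimethylcyclohex-3-en-1-yl (2R)-2-methylbutanoate
Conditions: 15, DCC, DMAP, CH2Cl2, 0 °C to rt
Reagents that add atoms: none
Why: Steglich esterification should acylate the hindered secondary alcohol with retention at the carbinol carbon, and the non-activated alpha stereocentre of the acid is expected to survive these mild conditions.

**Step 9**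
Reactants: 16 (1R,5S)-5-{[tert-butyl(dimethyl)silyl]oxymethyl}-4,6,6-trimethylcyclohex-3-en-1-yl (2R)-2-methylbutanoate
Product: 17 (1R,5S)-5-(hydroxymethyl)-4,6,6-trimethylcyclohex-3-en-1-yl (2R)-2-methylbutanoate
Conditions: HF·pyridine, THF, 0 °C to rt
Reagents that add atoms: none
Why: Fluoride cleavage of the primary silyl ether under acidic buffered conditions, which should avoid base-induced acyl migration from the C1 ester to the freed primary hydroxyl.

**Step 10**
Reactants: 17 (1R,5S)-5-(hydroxymethyl)-4,6,6-trimethylcyclohex-3-en-1-yl (2R)-2-methylbutanoate; 18 7-hydroxy-2H-chromen-2-one (umbelliferone)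
Product: 19 (1R,5S)-4,6,6-trimethyl-5-{[(2-oxo-2H-chromen-7-yl)oxy]methyl}cyclohex-3-en-1-yl (2R)-2-methylbutanoate
Conditions: 18, PPh3, DIAD, THF, 0 °C to rt
Reagents that add atoms: none
Why: Mitsunobu etherification of the primary alcohol with the acidic phenol should form the aryl ether at a CH2 group, so no stereocentre changes.

**Compound list**
1 | 3-methylbut-2-en-1-ol (prenol) | CC(C)=CCO | starting material
2 | [(2S)-3,3-dimethyloxiran-2-yl]methanol | CC1(C)O[C@H]1CO | intermediate
3 | tert-butyl{[(2S)-3,3-dimethyloxiran-2-yl]methoxy}dimethylsilane | CC1(C)O[C@H]1CO[Si](C)(C)C(C)(C)C | intermediate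
4 | prop-1-en-2-ylmagnesium bromide | CC(=C)[Mg]Br | starting material
5 | (3R)-3-{[tert-butyl(dimethyl)silyl]oxymethyl}-2,4-dimethylpent-4-en-2-ol | CC(C)(O)[C@@H](CO[Si](C)(C)C(C)(C)C)C(C)=C | intermediate
6 | methyl (3R)-3-{[tert-butyl(dimethyl)silyl]oxymethyl}-2,4-dimethylpent-4-en-2-yl oxalate | COC(=O)C(=O)OC(C)(C)[C@@H](CO[Si](C)(C)C(C)(C)C)C(C)=C | intermediate
7 | tert-butyl{[(2R)-3-(1,3,2-benzodioxaborol-2-yl)-3-methyl-2-(prop-1-en-2-yl)butyl]oxy}dimethylsilane | CC(C)(B1Oc2ccccc2O1)[C@@H](CO[Si](C)(C)C(C)(C)C)C(C)=C | intermediate (not isolated)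
8 | tert-butyldimethyl{[(2R)-3-methyl-2-(prop-1-en-2-yl)-3-(4,4,5,5-tetramethyl-1,3,2-dioxaborolan-2-yl)butyl]oxy}silane | CC(C)(B1OC(C)(C)C(C)(C)O1)[C@@H](CO[Si](C)(C)C(C)(C)C)C(C)=C | intermediate
9 | ethenyllithium | [Li]C=C | starting material
10 | ethenyl trifluoromethanesulfonate | C=COS(=O)(=O)C(F)(F)F | starting material
11 | lithium [(3R)-4-{[tert-butyl(dimethyl)silyl]oxy}-2-methyl-3-(prop-1-en-2-yl)butan-2-yl](ethenyl)(2,3-dimethylbutane-2,3-diolato)borate | [Li+].C=C[B-]1(OC(C)(C)C(C)(C)O1)C(C)(C)[C@@H](CO[Si](C)(C)C(C)(C)C)C(C)=C | intermediate (not isolated)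
12 | tert-butyl{[(2S,4R)-3,3-dimethyl-2-(prop-1-en-2-yl)-4-(4,4,5,5-tetramethyl-1,3,2-dioxaborolan-2-yl)hept-6-en-1-yl]oxy}dimethylsilane | C=CC[C@@H](B1OC(C)(C)C(C)(C)O1)C(C)(C)[C@@H](CO[Si](C)(C)C(C)(C)C)C(C)=C | intermediate (not isolated)
13 | (4R,6S)-6-{[tert-butyl(dimethyl)silyl]oxymethyl}-5,5,7-trimethylocta-1,7-dien-4-ol | C=CC[C@@H](O)C(C)(C)[C@@H](CO[Si](C)(C)C(C)(C)C)C(C)=C | intermediate
14 | (1R,5S)-5-{[tert-butyl(dimethyl)silyl]oxymethyl}-4,6,6-trimethylcyclohex-3-en-1-ol | O[C@@H]1CC=C(C)[C@H](CO[Si](C)(C)C(C)(C)C)C1(C)C | intermediate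
15 | (2R)-2-methylbutanoic acid | CC[C@@H](C)C(=O)O | starting material
16 | (1R,5S)-5-{[tert-butyl(dimethyl)silyl]oxymethyl}-4,6,6-trimethylcyclohex-3-en-1-yl (2R)-2-methylbutanoate | CC[C@@H](C)C(=O)O[C@@H]1CC=C(C)[C@H](CO[Si](C)(C)C(C)(C)C)C1(C)C | intermediate
17 | (1R,5S)-5-(hydroxymethyl)-4,6,6-trimethylcyclohex-3-en-1-yl (2R)-2-methylbutanoate | CC[C@@H](C)C(=O)O[C@@H]1CC=C(C)[C@H](CO)C1(C)C | intermediate
18 | 7-hydroxy-2H-chromen-2-one (umbelliferone) | Oc1ccc2ccc(=O)oc2c1 | starting material
19 | (1R,5S)-4,6,6-trimethyl-5-{[(2-oxo-2H-chromen-7-yl)oxy]methyl}cyclohex-3-en-1-yl (2R)-2-methylbutanoate | CC[C@@H](C)C(=O)O[C@@H]1CC=C(C)[C@H](COc2ccc3ccc(=O)oc3c2)C1(C)C | target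

**Totals**
Total step count: 10. Longest linear sequence: 10 steps (1 to 19).

**Steps most likely to fail**

1. Step 6 (proposed new method). The 1,2-shift of the hindered tertiary group may be too slow, so that direct Suzuki-type transfer of the vinyl group or protodeboronation of the ate complex takes over. Catalyst and existing stereocentre may also be mismatched, which would erode facial selectivity at C1. The fallback uses known chemistry (lithiation–borylation), sets out from 8 and returns at 12, which is oxidised to 13 as in step 6. But-3-en-1-yl N,N-diisopropylcarbamate F1 (from but-3-en-1-ol and N,N-diisopropylcarbamoyl chloride) is deprotonated with s-BuLi and (−)-sparteine in Et2O at −78 °C to give (1S)-1-lithiobut-3-en-1-yl N,N-diisopropylcarbamate F2. Addition of 8 gives, by borylation with retention, the lithium boron ate complex F3. Warming with MgBr2·OEt2 in MeOH–Et2O induces 1,2-migration of the tertiary group with inversion and loss of the carbamate, which gives 12 with C1 set by the reagent. The C2–C3 bond then comes with the butenyl unit, so the two bonds are no longer made in one operation.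

2. Step 5. Capture of the hindered tertiary radical by the diboron reagent may be slow, so that hydrogen abstraction, 1,2-vinyl migration of the homoallylic radical or chain termination wins. The fallback sets out from 6 and returns at 13; it leaves boron out and traps the radical with a faster reagent. Compound 6 is saponified with CsOH (THF–H2O) to the cesium oxalate F4. Photoredox fragmentation (Ir[dF(CF3)ppy]2(dtbbpy)PF6, blue LEDs, DME–DMF) in the presence of 4-methylbenzenesulfonyl cyanide gives the tertiary nitrile F5 by radical cyanation. Reduction with i-Bu2AlH (toluene, −78 °C; aqueous acid) gives the aldehyde F6. Asymmetric allylboration with B-allyldiisopinocampheylborane (the antipode that leads to the 4R alcohol; Et2O, −78 °C; then NaOH, H2O2) gives 13.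

3. Step 3. SN2 attack of the alkenyl copper species at the hindered secondary epoxide carbon may be slow, so that bromide opening at the tertiary carbon or rearrangement of the epoxide promoted by the magnesium salts competes. The fallback sets out from 3 and returns at 5; it uses a small, salt-free carbon nucleophile and builds the methyl-bearing alkene afterwards. Compound 3 is opened with lithium acetylide–ethylenediamine complex (LiC≡CH·H2NCH2CH2NH2) in DMSO at rt, by SN2 with inversion at the secondary carbon, to the alkynol F7. Zirconium-catalysed methylalumination (AlMe3, Cp2ZrCl2 cat., CH2Cl2; then H2O) adds methyl to the internal alkyne carbon and hydrogen to the terminus, which turns the ethynyl group into the prop-1-en-2-yl group and gives 5.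

**Further compounds**
F1 | step 6 | but-3-en-1-yl N,N-diisopropylcarbamate | C=CCCOC(=O)N(C(C)C)C(C)C
F2 | step 6 | (1S)-1-lithiobut-3-en-1-yl N,N-diisopropylcarbamate | C=CC[C@H]([Li])OC(=O)N(C(C)C)C(C)C
F3 | step 6 | lithium boron ate complex from F2 and 8 | [Li+].C=CC[C@H]([B-]1(OC(C)(C)C(C)(C)O1)C(C)(C)[C@@H](CO[Si](C)(C)C(C)(C)C)C(C)=C)OC(=O)N(C(C)C)C(C)C
F4 | step 5 | cesium oxalate, cesium (3R)-3-{[tert-butyl(dimethyl)silyl]oxymethyl}-2,4-dimethylpent-4-en-2-yl oxalate | [Cs+].[O-]C(=O)C(=O)OC(C)(C)[C@@H](CO[Si](C)(C)C(C)(C)C)C(C)=C
F5 | step 5 | tertiary nitrile, (3S)-3-{[tert-butyl(dimethyl)silyl]oxymethyl}-2,2,4-trimethylpent-4-enenitrile | N#CC(C)(C)[C@@H](CO[Si](C)(C)C(C)(C)C)C(C)=C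
F6 | step 5 | aldehyde, (3S)-3-{[tert-butyl(dimethyl)silyl]oxymethyl}-2,2,4-trimethylpent-4-enal | O=CC(C)(C)[C@@H](CO[Si](C)(C)C(C)(C)C)C(C)=C
F7 | step 3 | alkynol, (3R)-3-{[tert-butyl(dimethyl)silyl]oxymethyl}-2-methylpent-4-yn-2-ol | CC(C)(O)[C@@H](CO[Si](C)(C)C(C)(C)C)C#C
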